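**Strategy**

Everything rests on cutting the C3–C4 bond of ring A. Ring B (C5–C10, with the C8 methyl and the C9 carbonyl) is the ring of (R)-carvone, whose isopropenyl group on C5 is the future gem-dimethyl carbon C4. Protonation turns that group into the tertiary C4 cation, which the silicon-bearing carbon C3 of a (Z)-vinylsilane tethered to C10 captures. This one operation closes ring A, completes the gem-dimethyl group, leaves a C2–C3 alkene and, because the two arms are trans on ring B, gives only the trans ring fusion. The precursor is 6-methyl-6-[(Z)-3-(trimethylsilyl)allyl]carvone with the allyl arm trans to isopropenyl.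

Key step: step 5

Remarks and assumptions
- Labdane numbering is used for the bicyclic compounds: C1–C10 decalin, C17 on C8, C18/C19 on C4, C20 on C10, side chain C11–C16 with C15 the carboxyl carbon. α is the face of H5, β the face of the C10 methyl. The target is (5S,8R,9R,10S,13S).
- Assumed purchasable: (R)-carvone, iodomethane, 3-(trimethylsilyl)prop-2-yn-1-ol and methyl hydrogen (R)-3-methylglutarate.
- The vinylsilane is built as the Z isomer on purpose: a silyl group cis to the tether can be replaced with retention to give the cis ring alkene, and it lies axial in the closing chair.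
- Alkene 25 may form as either geometric isomer. Both converge in step 16, so its SMILES carries no alkene descriptor.

**Route**

Step 1
Reactants: 1 (R)-(−)-carvone; 2 iodomethane
Product: 4 trans-6-methylcarvone [(5R,6S)-2,6-dimethyl-5-(prop-1-en-2-yl)cyclohex-2-en-1-one], via lithium enolate of carvone 3 (not isolated)
Conditions: LiN(iPr)2 (LDA), THF, −78 °C; then MeI, −78 → −20 °C
Reagents that add atoms: iodomethane, CI
Why: Kinetic α′-deprotonation gives the cross-conjugated enolate, whose alkylation (enolate alkylation) places the methyl mainly anti to the isopropenyl group; the C6 configuration does not matter because C6 is enolised again in step 4.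

Step 2
Reactants: 5 3-(trimethylsilyl)prop-2-yn-1-ol
Product: 6 (Z)-3-(trimethylsilyl)prop-2-en-1-ol
Conditions: H2 (1 atm), Ni(OAc)2·4H2O/NaBH4 (P-2 nickel boride), ethylenediamine, EtOH, rt
Reagents that add atoms: none
Why: Syn semihydrogenation of the silylalkyne on the amine-poisoned nickel boride surface should stop at the cis alkene, which fixes the Z geometry.

Step 3
Reactants: 6 (Z)-3-(trimethylsilyl)prop-2-en-1-ol
Product: 7 (Z)-(3-bromoprop-1-en-1-yl)trimethylsilane
Conditions: CBr4, PPh3, CH2Cl2, 0 °C
Reagents that add atoms: carbon tetrabromide, BrC(Br)(Br)Br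
Why: Appel bromination converts the primary allylic alcohol into the bromide under neutral conditions that should neither isomerise the alkene nor cleave the vinyl C–Si bond.

Step 4
Reactants: 4 trans-6-methylcarvone; 7 (Z)-(3-bromoprop-1-en-1-yl)trimethylsilane
Product: 9 (5S,6S)-2,6-dimethyl-5-(prop-1-en-2-yl)-6-[(2Z)-3-(trimethylsilyl)prop-2-en-1-yl]cyclohex-2-en-1-one (silylallyl trans to isopropenyl; methyl cis), via lithium enolate of 6-methylcarvone 8 (not isolated)
Conditions: LiN(iPr)2, THF, −78 → −20 °C; then 7, DMPU, −78 °C → rt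
Reagents that add atoms: none
Why: SN2 alkylation of the tetrasubstituted α′-enolate by the allylic bromide (enolate alkylation) occurs on the face anti to the adjacent isopropenyl group, which sets quaternary C10 with the silylallyl arm trans to the isopropenyl arm.

Step 5
Reactants: 9 (5S,6S)-6-methyl-6-[(Z)-3-(trimethylsilyl)allyl]carvone
Product: 12 (4aS,8aS)-2,5,5,8a-tetramethyl-4a,5,8,8a-tetrahydronaphthalen-1(4H)-one (trans-fused dienone: C9 ketone; alkenes C2=C3 and C7=C8), via tertiary C4 cation 10 (not isolated), via β-silyl C2 cation 11 (not isolated)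
Conditions: HCO2H (98%), rt → 40 °C
Reagents that add atoms: none
Why: Formic acid protonates the isopropenyl group in the Markovnikov sense to the tertiary C4 cation 10, the silicon-bearing carbon C3 of the vinylsilane attacks it to give the β-silyl cation 11, and loss of the silyl group to formate leaves the C2–C3 alkene; this is a vinylsilane-terminated cation–olefin cyclization with ipso substitution of silicon. Ring A closes in the 6-endo mode through a chair-like transition state, whereas 5-exo closure through C2 would put the charge α to silicon, where it gains no stabilisation. No new stereocentre is formed: C5 comes from carvone and C10 from step 4, and because the cationic arm on C5 and the nucleophilic arm on C10 are trans-diequatorial on ring B only the trans-fused decalin can result. The step needs ipso closure to outrun protodesilylation and proton loss from the cation, and the Z geometry secures this: in the chair the cis silyl group becomes axial on C3, so the C–Si bond overlaps with the developing empty orbital on C2 and the endocyclic cis alkene forms with retention. An E silyl group would sit equatorial, orthogonal to that orbital, and would not assist closure. The enone alkene is too electron-poor to be protonated or to compete as a nucleophile.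

Step 6
Reactants: 12 trans-fused dienone
Product: 13 (2R,4aS,8aS)-2,5,5,8a-tetramethyloctahydronaphthalen-1(2H)-one (saturated C9 ketone; C8 methyl α and equatorial)
Conditions: H2 (1 atm), 10% Pd/C, EtOAc, rt; then NaOMe (cat.), MeOH, rt
Reagents that add atoms: none
Why: Heterogeneous catalytic hydrogenation should saturate the ring A alkene and the enone alkene without touching the hindered ketone, and brief base equilibration settles the epimerisable C8 methyl equatorial, a centre that is erased anyway in step 7.

Step 7
Reactants: 13 saturated C9 ketone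
Product: 15 (2R,4aS,8aS)-2-hydroxy-2,5,5,8a-tetramethyloctahydronaphthalen-1(2H)-one (8α-OH; 8β-CH3), via potassium C8–C9 enolate 14 (not isolated)
Conditions: KN(SiMe3)2 (KHMDS), THF, −78 → 0 °C; then 2-(phenylsulfonyl)-3-phenyloxaziridine, −78 °C; AcOH quench
Reagents that add atoms: 2-(phenylsulfonyl)-3-phenyloxaziridine, O=S(=O)(N1OC1c1ccccc1)c1ccccc1
Why: Davis enolate hydroxylation: only C8 can enolise, and the oxaziridine should transfer oxygen to planar C8 on the α face, away from the axial C10 methyl that covers the β face, giving 8α-OH with the methyl β.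

Step 8
Reactants: 15 α-hydroxy ketone
Product: 16 (2R,4aS,8aS)-2,5,5,8a-tetramethyl-2-(triethylsilyloxy)octahydronaphthalen-1(2H)-one
Conditions: Et3SiOTf, 2,6-lutidine, CH2Cl2, 0 °C
Reagents that add atoms: triethylsilyl trifluoromethanesulfonate, CC[Si](CC)(CC)OS(=O)(=O)C(F)(F)F
Why: Silyl triflate silylation is the standard way to cap a hindered tertiary alcohol, and the ketone has no α-hydrogen left, so no enol ether can form.

Step 9
Reactants: 17 methyl hydrogen (R)-3-methylglutarate
Product: 18 methyl (3R)-5-hydroxy-3-methylpentanoate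
Conditions: BH3·SMe2, THF, 0 °C → rt; MeOH quench
Reagents that add atoms: none
Why: Chemoselective borane reduction takes the carboxylic acid much faster than the ester, and the stereocentre, β to both carbonyl groups, is not touched.

Step 10
Reactants: 18 methyl (3R)-5-hydroxy-3-methylpentanoate
Product: 19 methyl (3R)-5-(tert-butyldimethylsilyloxy)-3-methylpentanoate
Conditions: tBuMe2SiCl, imidazole, DMF, rt
Reagents that add atoms: tert-butyldimethylsilyl chloride, CC(C)(C)[Si](C)(C)Cl
Why: Silyl ether formation at the primary alcohol, carried out at once so that the hydroxy ester cannot lactonise.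

Step 11
Reactants: 19 silyloxy ester
Product: 20 (3S)-5-(tert-butyldimethylsilyloxy)-3-methylpentan-1-ol
Conditions: LiAlH4, Et2O, 0 °C; then H2O
Reagents that add atoms: none
Why: Hydride reduction of the ester to the primary alcohol leaves the silyl ether intact.

Step 12
Reactants: 20 mono-silylated diol
Product: 21 tert-butyl{[(3R)-5-iodo-3-methylpentyl]oxy}dimethylsilane
Conditions: I2, PPh3, imidazole, CH2Cl2, 0 °C → rt
Reagents that add atoms: iodine, II
Why: Appel-type iodination of a primary alcohol (phosphonium activation, SN2 by iodide).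

Step 13
Reactants: 21 silyloxy iodide; 16 α-silyloxy ketone
Product: 23 C9 tertiary alcohol (labdane skeleton; 9β-OH with the side chain α on C9; 8α-OSiEt3; 15-OSiMe2tBu; 13S), via primary alkyllithium 22 (not isolated)
Conditions: 21, t-BuLi (2.1 equiv), Et2O/pentane, −78 °C; then 16, −78 → −30 °C; H2O at −78 °C
Reagents that add atoms: none
Why: Iodine–lithium exchange gives the primary alkyllithium, which should add (1,2-addition of an organolithium) to the non-enolisable ketone along the open axial α trajectory, the β side being closed by the axial methyls on C8 and C10; the C9 configuration formed is irrelevant because C9 becomes trigonal in step 14.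

Step 14
Reactants: 23 C9 tertiary alcohol
Product: 25 (13S)-15-(tert-butyldimethylsilyloxy)-8α-(triethylsilyloxy)labd-9(11)-ene, via C9 chlorosulfite 24 (not isolated)
Conditions: SOCl2, pyridine, CH2Cl2, −20 → 0 °C
Reagents that add atoms: none
Why: Dehydration of a tertiary alcohol through its chlorosulfite with pyridine-mediated E2 loss of a C11 hydrogen; C8 and C10 carry no hydrogen, so the exocyclic C9=C11 alkene is the only elimination product possible, and the buffered medium should spare both silyl ethers.

Step 15
Reactants: 25 bis-silyl ether alkene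
Product: 26 (13S)-labd-9(11)-ene-8α,15-diol
Conditions: Bu4NF, THF, rt → 50 °C
Reagents that add atoms: none
Why: Fluoride-mediated desilylation removes the primary and the tertiary silyl ether in one operation and leaves the alkene untouched.

Step 16
Reactants: 26 allylic diol
Product: 27 (13S)-labdane-8α,15-diol
Conditions: H2 (1 atm), [Ir(cod)(PCy3)(py)]PF6 (Crabtree's catalyst, 5 mol %), CH2Cl2, rt
Reagents that add atoms: none
Why: Hydroxyl-directed homogeneous hydrogenation: the cationic iridium catalyst reduces hindered trisubstituted alkenes and can bind the allylic C8 hydroxyl, so hydrogen should reach C9 from the α face, which is also the only open one (axial methyls on C8 and C10 block β), setting 9α-H with the side chain β and equatorial.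

Step 17
Reactants: 27 (13S)-labdane-8α,15-diol
Product: 28 (13S)-8α-hydroxylabdan-15-oic acid (labdanolic acid)
Conditions: TEMPO (cat.), PhI(OAc)2, MeCN/H2O 1:1, rt
Reagents that add atoms: water, O
Why: Oxoammonium-mediated oxidation takes the primary alcohol through the aldehyde hydrate to the carboxylic acid, while the tertiary C8 alcohol cannot be oxidised.

Step 18
Reactants: 28 labdanolic acid
Product: 29 (5S,8R,9R,10S,13S)-8-formyloxylabdan-15-oic acid (target)
Conditions: HCO2H/Ac2O (55 °C, giving AcOCHO); then 28, pyridine, CH2Cl2, 0 °C → rt; aqueous work-up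
Reagents that add atoms: acetic formic anhydride, CC(=O)OC=O
Why: O-Formylation with acetic formic anhydride, whose formyl carbon is the more electrophilic and less hindered acyl site, should reach the hindered tertiary alcohol; any mixed anhydride formed at the carboxyl group is hydrolysed in the work-up.

**Compound list**

1 | (R)-(−)-carvone | CC1=CC[C@@H](C(C)=C)CC1=O | starting material
2 | iodomethane | CI | starting material
3 | lithium enolate of carvone (C1–C6 enolate; formed in the flask, not isolated) | CC1=CC[C@@H](C(C)=C)C=C1[O-].[Li+] | intermediate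
4 | trans-6-methylcarvone, (5R,6S)-2,6-dimethyl-5-(prop-1-en-2-yl)cyclohex-2-en-1-one (the C6 epimer may accompany it and converges in step 4) | CC1=CC[C@@H](C(C)=C)[C@H](C)C1=O | intermediate
5 | 3-(trimethylsilyl)prop-2-yn-1-ol | C[Si](C)(C)C#CCO | starting material
6 | (Z)-3-(trimethylsilyl)prop-2-en-1-ol | C[Si](C)(C)/C=C\CO | intermediate
7 | (Z)-(3-bromoprop-1-en-1-yl)trimethylsilane | C[Si](C)(C)/C=C\CBr | intermediate
8 | lithium enolate of 6-methylcarvone (formed in the flask, not isolated) | CC1=CC[C@@H](C(C)=C)C(C)=C1[O-].[Li+] | intermediate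
9 | (5S,6S)-2,6-dimethyl-5-(prop-1-en-2-yl)-6-[(2Z)-3-(trimethylsilyl)prop-2-en-1-yl]cyclohex-2-en-1-one (key-step precursor; silylallyl trans to isopropenyl) | CC1=CC[C@@H](C(C)=C)[C@](C)(C/C=C\[Si](C)(C)C)C1=O | intermediate
10 | tertiary C4 cation from 9 (formed in the flask, not isolated) | CC1=CC[C@@H]([C+](C)C)[C@](C)(C/C=C\[Si](C)(C)C)C1=O | intermediate
11 | β-silyl C2 cation (ring A closed; 3α-SiMe3 axial; formed in the flask, not isolated) | CC1=CC[C@H]2C(C)(C)[C@H]([Si](C)(C)C)[CH+]C[C@]2(C)C1=O | intermediate
12 | (4aS,8aS)-2,5,5,8a-tetramethyl-4a,5,8,8a-tetrahydronaphthalen-1(4H)-one (key-step product) | CC1=CC[C@H]2C(C)(C)C=CC[C@]2(C)C1=O | intermediate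
13 | (2R,4aS,8aS)-2,5,5,8a-tetramethyloctahydronaphthalen-1(2H)-one | C[C@@H]1CC[C@H]2C(C)(C)CCC[C@]2(C)C1=O | intermediate
14 | potassium C8–C9 enolate of 13 (formed in the flask, not isolated) | CC1=C([O-])[C@@]2(C)CCCC(C)(C)[C@@H]2CC1.[K+] | intermediate
15 | (2R,4aS,8aS)-2-hydroxy-2,5,5,8a-tetramethyloctahydronaphthalen-1(2H)-one (8α-OH, 8β-CH3) | C[C@@]1(O)CC[C@H]2C(C)(C)CCC[C@]2(C)C1=O | intermediate
16 | (2R,4aS,8aS)-2,5,5,8a-tetramethyl-2-(triethylsilyloxy)octahydronaphthalen-1(2H)-one | C[C@@]1(O[Si](CC)(CC)CC)CC[C@H]2C(C)(C)CCC[C@]2(C)C1=O | intermediate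
17 | methyl hydrogen (R)-3-methylglutarate, (3R)-5-methoxy-3-methyl-5-oxopentanoic acid | C[C@@H](CC(=O)OC)CC(=O)O | starting material
18 | methyl (3R)-5-hydroxy-3-methylpentanoate | C[C@@H](CC(=O)OC)CCO | intermediate
19 | methyl (3R)-5-(tert-butyldimethylsilyloxy)-3-methylpentanoate | C[C@@H](CC(=O)OC)CCO[Si](C)(C)C(C)(C)C | intermediate
20 | (3S)-5-(tert-butyldimethylsilyloxy)-3-methylpentan-1-ol | C[C@@H](CCO)CCO[Si](C)(C)C(C)(C)C | intermediate
21 | tert-butyl{[(3R)-5-iodo-3-methylpentyl]oxy}dimethylsilane | C[C@@H](CCI)CCO[Si](C)(C)C(C)(C)C | intermediate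
22 | primary alkyllithium from 21 (formed in the flask, not isolated) | C[C@@H](CC[Li])CCO[Si](C)(C)C(C)(C)C | intermediate
23 | C9 tertiary alcohol: 9β-hydroxy, side chain α on C9, 8α-triethylsilyloxy, 15-(tert-butyldimethylsilyloxy), 13S | C[C@@H](CC[C@@]1(O)[C@@]2(C)CCCC(C)(C)[C@@H]2CC[C@@]1(C)O[Si](CC)(CC)CC)CCO[Si](C)(C)C(C)(C)C | intermediate
24 | C9 chlorosulfite of 23 (formed in the flask, not isolated) | C[C@@H](CC[C@@]1(OS(=O)Cl)[C@@]2(C)CCCC(C)(C)[C@@H]2CC[C@@]1(C)O[Si](CC)(CC)CC)CCO[Si](C)(C)C(C)(C)C | intermediate
25 | (13S)-15-(tert-butyldimethylsilyloxy)-8α-(triethylsilyloxy)labd-9(11)-ene | C[C@@H](CC=C1[C@@]2(C)CCCC(C)(C)[C@@H]2CC[C@@]1(C)O[Si](CC)(CC)CC)CCO[Si](C)(C)C(C)(C)C | intermediate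
26 | (13S)-labd-9(11)-ene-8α,15-diol | C[C@@H](CC=C1[C@@]2(C)CCCC(C)(C)[C@@H]2CC[C@@]1(C)O)CCO | intermediate
27 | (13S)-labdane-8α,15-diol | C[C@@H](CC[C@@H]1[C@@]2(C)CCCC(C)(C)[C@@H]2CC[C@@]1(C)O)CCO | intermediate
28 | (13S)-8α-hydroxylabdan-15-oic acid (labdanolic acid) | C[C@@H](CC[C@@H]1[C@@]2(C)CCCC(C)(C)[C@@H]2CC[C@@]1(C)O)CC(=O)O | intermediate
29 | (5S,8R,9R,10S,13S)-8-formyloxylabdan-15-oic acid | C[C@@H](CC[C@@H]1[C@@]2(C)CCCC(C)(C)[C@@H]2CC[C@@]1(C)OC=O)CC(=O)O | target

**Totals**

Total step count: 18. Longest linear sequence: 13 steps (2, 3, 4, 5, 6, 7, 8, 13, 14, 15, 16, 17, 18), counted from 3-(trimethylsilyl)prop-2-yn-1-ol 5. The branch from (R)-carvone 1 joins this line at step 4, and the side-chain branch from 17 (steps 9 to 12) joins it at step 13.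

**Steps most likely to fail**

1. Step 5. Protodesilylation of the vinylsilane, or capture or deprotonation of the C4 cation in the protic medium, may outrun ring closure. The fallback sets out from 9 and returns at 12. Dry HCl in CH2Cl2 at −20 °C adds across the isopropenyl group in the Markovnikov sense to give the tertiary chloride 5-(2-chloropropan-2-yl)-2,6-dimethyl-6-[(Z)-3-(trimethylsilyl)allyl]cyclohex-2-en-1-one F1. SnCl4 in CH2Cl2 at −78 °C then ionises F1 to the same C4 cation under aprotic conditions, where neither formate capture nor protonolysis of the C–Si bond can intervene, and ipso closure gives 12.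

2. Step 13. The sp3 organolithium may fail to reach the carbonyl carbon flanked by two quaternary centres, or the triethylsilyl group may migrate to the new alkoxide. The fallback sets out from 16 and returns at 23, using a slimmer sp nucleophile. (R)-But-3-yn-2-ol is mesylated (MsCl, Et3N) to (R)-but-3-yn-2-yl methanesulfonate F2. Sodium dimethyl malonate (NaH, THF/DMF) displaces the mesylate with inversion to give dimethyl 2-[(2R)-but-3-yn-2-yl]propanedioate F3. Krapcho demethoxycarbonylation (LiCl, wet DMSO, 150 °C) gives methyl (3R)-3-methylpent-4-ynoate F4, LiAlH4 gives (3R)-3-methylpent-4-yn-1-ol F5, and tBuMe2SiCl/imidazole gives tert-butyldimethyl{[(3R)-3-methylpent-4-yn-1-yl]oxy}silane F6. The lithium acetylide of F6 (n-BuLi, THF, −78 °C) adds to 16 from the α face to give the C9 propargylic alcohol F7, and hydrogenation of the triple bond (H2, PtO2, EtOAc) gives 23.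

3. Step 14. The chlorosulfite may ionise before a C11 hydrogen is removed, and the axial C8 methyl may then shift to C9 (a semipinacol pathway) in place of E2 elimination. The fallback sets out from 23 and returns at 27, passing C9 as a radical. The alkoxide of 23 (n-BuLi, THF, −78 °C) is acylated with methyl chlorooxoacetate to the C9 methyl oxalate F8. Bu3SnH/AIBN in refluxing toluene (radical deoxygenation of a tertiary oxalate) should give (13S)-15-(tert-butyldimethylsilyloxy)-8α-(triethylsilyloxy)labdane F9, with hydrogen delivered to the C9 radical from the open α face. Bu4NF then gives 27, so steps 15 and 16 are not needed.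

**Further compounds**

F1 | step 5 | 5-(2-chloropropan-2-yl)-2,6-dimethyl-6-[(Z)-3-(trimethylsilyl)allyl]cyclohex-2-en-1-one (configuration as in 9) | CC1=CC[C@@H](C(C)(C)Cl)[C@](C)(C/C=C\[Si](C)(C)C)C1=O
F2 | step 13 | (R)-but-3-yn-2-yl methanesulfonate | C[C@H](C#C)OS(C)(=O)=O
F3 | step 13 | dimethyl 2-[(2R)-but-3-yn-2-yl]propanedioate | C[C@@H](C#C)C(C(=O)OC)C(=O)OC
F4 | step 13 | methyl (3R)-3-methylpent-4-ynoate | C[C@@H](C#C)CC(=O)OC
F5 | step 13 | (3R)-3-methylpent-4-yn-1-ol | C[C@@H](C#C)CCO
F6 | step 13 | tert-butyldimethyl{[(3R)-3-methylpent-4-yn-1-yl]oxy}silane | C[C@@H](C#C)CCO[Si](C)(C)C(C)(C)C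
F7 | step 13 | C9 propargylic alcohol (9β-OH, alkynyl side chain α, 8α-triethylsilyloxy, 15-silyloxy, 13R) | C[C@@H](C#C[C@@]1(O)[C@@]2(C)CCCC(C)(C)[C@@H]2CC[C@@]1(C)O[Si](CC)(CC)CC)CCO[Si](C)(C)C(C)(C)C
F8 | step 14 | C9 methyl oxalate of 23 | C[C@@H](CC[C@@]1(OC(=O)C(=O)OC)[C@@]2(C)CCCC(C)(C)[C@@H]2CC[C@@]1(C)O[Si](CC)(CC)CC)CCO[Si](C)(C)C(C)(C)C
F9 | step 14 | (13S)-15-(tert-butyldimethylsilyloxy)-8α-(triethylsilyloxy)labdane | C[C@@H](CC[C@@H]1[C@@]2(C)CCCC(C)(C)[C@@H]2CC[C@@]1(C)O[Si](CC)(CC)CC)CCO[Si](C)(C)C(C)(C)C
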